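**Retrosynthetic overview**

1. The target (flavanone numbering O1, C2, C3, C4, C4a, C5–C8, C8a; ring A = benzo ring, ring B = 2-aryl group, ring C = pyranone) comes from global hydrogenolysis and decarboxylation of a 5,6,3'-tri-O-benzyl chromanone carrying a benzyl ester on C3. The ester is a traceless activating group, and C3 is set trans to C2 on ketonisation.
2. That chromanone comes from a one-pot union of two halves that builds ring C: C3–C4 by acylation of the alkoxide–enolate dianion of a β-hydroxy-α-methoxy ester with a ring-A Weinreb amide, then O1–C8a by capture of a C8–C8a aryne by the alkoxide on C2.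
3. Enabling feature: ring A has its single hydrogen on C8, flanked by C7–OMe and by the ring-fusion carbon C8a, which carries O1 and is ortho to C4a–C4(=O). A bromine on C8 therefore gives the C8–C8a aryne, the C4 tether and the C7 methoxy group both send O1 to C8a, and C8 ends as C–H.
4. The β-hydroxy ester (source of C2, R) comes from asymmetric transfer hydrogenation with dynamic kinetic resolution of the β-keto ester made from benzyl methoxyacetate and 3-(benzyloxy)-4-methoxybenzoic acid.
5. The Weinreb amide comes from 2,3-dihydroxy-4-methoxybenzaldehyde by benzylation, C5 bromination, oxidation and amidation. Rings A and B are bought; ring C is the only ring made (step 8).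

Key step: step 8

Remark on the chemistry: ring positions are named by flavanone numbering also in open-chain precursors (marked "future"); the C3 configuration shown for the ester-bearing intermediates is a prediction and has no bearing on the outcome, because step 9 erases it.

**Route**

Step 1
Reactants: 1 2,3-dihydroxy-4-methoxybenzaldehyde
Product: 2 2,3-bis(benzyloxy)-4-methoxybenzaldehyde
Conditions: BnBr, K2CO3, DMF, 60 °C
Reagents that add atoms: benzyl bromide, BrCc1ccccc1
Why: Williamson ether synthesis, in which both phenoxides (including the hydrogen-bonded 2-OH) are benzylated and the aldehyde is inert.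

Step 2
Reactants: 2 2,3-bis(benzyloxy)-4-methoxybenzaldehyde
Product: 3 2,3-bis(benzyloxy)-5-bromo-4-methoxybenzaldehyde
Conditions: N-bromosuccinimide, MeCN, rt, dark
Reagents that add atoms: N-bromosuccinimide, O=C1CCC(=O)N1Br
Why: Electrophilic aromatic bromination should go to C5 only, since C5 is ortho to the coplanar 4-OMe, para to the 2-benzyloxy group and meta to the formyl group, whereas C6 is ortho to the formyl group.

Step 3
Reactants: 3 2,3-bis(benzyloxy)-5-bromo-4-methoxybenzaldehyde
Product: 4 2,3-bis(benzyloxy)-5-bromo-4-methoxybenzoic acid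
Conditions: NaClO2, NaH2PO4, 2-methyl-2-butene, t-BuOH–THF–H2O, rt
Reagents that add atoms: sodium chlorite, [Na+].[O-]Cl=O
Why: Pinnick oxidation, in which chlorous acid converts the aldehyde to the acid and 2-methyl-2-butene scavenges HOCl so that the electron-rich ring and the benzyl ethers are not chlorinated.

Step 4
Reactants: 4 2,3-bis(benzyloxy)-5-bromo-4-methoxybenzoic acid
Product: 6 2,3-bis(benzyloxy)-5-bromo-N,4-dimethoxy-N-methylbenzamide, via acyl imidazole 5 (not isolated)
Conditions: 1,1'-carbonyldiimidazole, THF, rt; then MeNH(OMe)·HCl, rt to 40 °C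
Reagents that add atoms: N,O-dimethylhydroxylamine hydrochloride, CNOC.Cl
Why: Amide formation through the acyl imidazole, which activates the ortho-substituted acid under neutral conditions and is then acylated onto the hydroxylamine nitrogen, the liberated imidazole acting as base.

Step 5
Reactants: 7 methoxyacetyl chloride
Product: 8 benzyl 2-methoxyacetate
Conditions: BnOH, Et3N, CH2Cl2, 0 °C to rt
Reagents that add atoms: benzyl alcohol, OCc1ccccc1
Why: Acylation of an alcohol by an acid chloride with an amine base, a standard esterification.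

Step 6
Reactants: 8 benzyl 2-methoxyacetate; 9 3-(benzyloxy)-4-methoxybenzoic acid
Product: 12 benzyl 3-[3-(benzyloxy)-4-methoxyphenyl]-2-methoxy-3-oxopropanoate (racemic, C2 labile), via acyl imidazole 10 (not isolated), via lithium enolate 11 (not isolated)
Conditions: 9, 1,1'-carbonyldiimidazole, THF, rt; 8, LiN(SiMe3)2 (2.2 equiv), THF, −78 °C; combine, −78 to 0 °C; AcOH
Reagents that add atoms: none
Why: Crossed Claisen condensation, in which enolate 11 is C-acylated by the non-enolisable acyl imidazole 10 and deprotonation of the acidic β-keto ester by the second equivalent of base makes the step irreversible.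

Step 7
Reactants: 12 benzyl 3-[3-(benzyloxy)-4-methoxyphenyl]-2-methoxy-3-oxopropanoate
Product: 13 benzyl (2S,3R)-3-[3-(benzyloxy)-4-methoxyphenyl]-3-hydroxy-2-methoxypropanoate
Conditions: RuCl(p-cymene)[(S,S)-TsDPEN] (2 mol%), HCO2H–Et3N (5:2), CH2Cl2, 35 °C
Reagents that add atoms: none
Why: Noyori asymmetric transfer hydrogenation with dynamic kinetic resolution, in which C2 epimerises through the enol faster than reduction and the (S,S)-ligated ruthenium hydride is expected, by the aryl-ketone model known for α-alkoxy β-keto esters, to give the (3R) carbinol (future C2) as the syn isomer; only the carbinol centre matters later.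

Step 8
Reactants: 13 benzyl (2S,3R)-3-[3-(benzyloxy)-4-methoxyphenyl]-3-hydroxy-2-methoxypropanoate; 6 2,3-bis(benzyloxy)-5-bromo-N,4-dimethoxy-N-methylbenzamide
Product: 18 benzyl (2R,3R)-5,6-bis(benzyloxy)-2-[3-(benzyloxy)-4-methoxyphenyl]-3,7-dimethoxy-4-oxochromane-3-carboxylate, via dilithium dianion 14 (not isolated), via tetrahedral adduct 15 (not isolated), via aryne 16 (not isolated), via aryllithium 17 (not isolated)
Conditions: lithium 2,2,6,6-tetramethylpiperidide (2.2 equiv), THF, −78 to −40 °C; 6, −78 to −20 °C; lithium 2,2,6,6-tetramethylpiperidide (2.0 equiv), −78 to −30 °C; AcOH, −78 °C to rt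
Reagents that add atoms: none
Why: The lithium amide turns 13 into the chelated alkoxide–enolate dianion 14 (Fráter–Seebach type), whose enolate carbon (future C3) acylates Weinreb amide 6 (Claisen-type acylation of an ester enolate by an N-methoxy-N-methylamide) and stops at the lithium-chelated tetrahedral adduct 15, so that no C4 ketone, and hence no retro-aldol path that could scramble the future C2, exists while base is present. The second charge of base removes the only hydrogen ortho to bromine, C8a–H (also directed by the neighbouring α-amino alkoxide), LiBr is lost and the C8–C8a aryne 16 is captured by the tethered lithium alkoxide, the closest precedents being amide-base dehydrobromination of bromoarenes and the benzyne cyclisation of tethered alkoxides to chromans. Ring C closes by 6-exo addition of O1 to the aryne carbon C8a to give aryllithium 17, and the acetic acid quench protonates C8 and collapses the aminal to the C4 ketone. The step needs attack at C8a and not at C8: the tether admits only C8a (attack at C8 would need a bridged seven-membered ring) and the C7 methoxy group polarises the aryne in the same sense (nucleophile meta, carbanion ortho to OMe). No bond to the future C2 is made or broken, so it keeps the configuration of 13 and is (R) in 18; C3 is set by approach of the amide anti to the carbinol substituent of the chelated dianion (the anti rule of such dianions), and its configuration is of no consequence.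

Step 9
Reactants: 18 benzyl (2R,3R)-5,6-bis(benzyloxy)-2-[3-(benzyloxy)-4-methoxyphenyl]-3,7-dimethoxy-4-oxochromane-3-carboxylate
Product: 21 (2R,3R)-5,6-dihydroxy-2-(3-hydroxy-4-methoxyphenyl)-3,7-dimethoxychroman-4-one (CNP0393633.1), via keto acid 19 (not isolated), via enol 20 (not isolated)
Conditions: H2 (1 atm), Pd/C (10 wt% Pd), EtOAc–MeOH, rt; then cat. AcOH, MeOH, 40 °C, argon
Reagents that add atoms: none
Why: Hydrogenolysis removes the three benzyl ethers and the benzyl ester, the β-keto acid 19 loses CO2 through the cyclic six-membered transition state to enol 20, and ketonisation under control of C2 should set C3 as (R), because axial protonation gives the 2,3-trans diequatorial isomer, which is also the thermodynamic one, and the acid equilibrates any cis isomer through the enol without touching C2.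

**Compound list**

1 | 2,3-dihydroxy-4-methoxybenzaldehyde | COc1ccc(C=O)c(O)c1O | starting material
2 | 2,3-bis(benzyloxy)-4-methoxybenzaldehyde | COc1ccc(C=O)c(OCc2ccccc2)c1OCc1ccccc1 | intermediate
3 | 2,3-bis(benzyloxy)-5-bromo-4-methoxybenzaldehyde | COc1c(Br)cc(C=O)c(OCc2ccccc2)c1OCc1ccccc1 | intermediate
4 | 2,3-bis(benzyloxy)-5-bromo-4-methoxybenzoic acid | COc1c(Br)cc(C(=O)O)c(OCc2ccccc2)c1OCc1ccccc1 | intermediate
5 | [2,3-bis(benzyloxy)-5-bromo-4-methoxyphenyl](1H-imidazol-1-yl)methanone | COc1c(Br)cc(C(=O)n2ccnc2)c(OCc2ccccc2)c1OCc1ccccc1 | intermediate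
6 | 2,3-bis(benzyloxy)-5-bromo-N,4-dimethoxy-N-methylbenzamide | COc1c(Br)cc(C(=O)N(C)OC)c(OCc2ccccc2)c1OCc1ccccc1 | intermediate
7 | methoxyacetyl chloride | COCC(=O)Cl | starting material
8 | benzyl 2-methoxyacetate | COCC(=O)OCc1ccccc1 | intermediate
9 | 3-(benzyloxy)-4-methoxybenzoic acid | COc1ccc(cc1OCc1ccccc1)C(=O)O | starting material
10 | [3-(benzyloxy)-4-methoxyphenyl](1H-imidazol-1-yl)methanone | COc1ccc(cc1OCc1ccccc1)C(=O)n1ccnc1 | intermediate
11 | lithium 1-(benzyloxy)-2-methoxyethen-1-olate (lithium enolate of 8, geometry not specified) | [Li+].[O-]C(=COC)OCc1ccccc1 | intermediate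
12 | benzyl 3-[3-(benzyloxy)-4-methoxyphenyl]-2-methoxy-3-oxopropanoate (racemic, C2 labile) | COc1ccc(cc1OCc1ccccc1)C(=O)C(OC)C(=O)OCc1ccccc1 | intermediate
13 | benzyl (2S,3R)-3-[3-(benzyloxy)-4-methoxyphenyl]-3-hydroxy-2-methoxypropanoate | COc1ccc(cc1OCc1ccccc1)[C@@H](O)[C@H](OC)C(=O)OCc1ccccc1 | intermediate
14 | dilithium alkoxide–enolate of 13 ((R) carbinol, enolate geometry not specified) | COc1ccc(cc1OCc1ccccc1)[C@@H]([O-])C(OC)=C([O-])OCc1ccccc1.[Li+].[Li+] | intermediate
15 | dilithium salt of the tetrahedral adduct of 14 with 6 (C3–C4 bond formed, C4 as C(OLi)(NMeOMe) of unspecified configuration, bromine on C8) | COc1ccc(cc1OCc1ccccc1)[C@@H]([O-])[C@](OC)(C(=O)OCc1ccccc1)C([O-])(N(C)OC)c1cc(Br)c(OC)c(OCc2ccccc2)c1OCc1ccccc1.[Li+].[Li+] | intermediate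
16 | C8–C8a aryne derived from 15 by loss of LiBr (dilithium salt) | COc1ccc(cc1OCc1ccccc1)[C@@H]([O-])[C@](OC)(C(=O)OCc1ccccc1)C([O-])(N(C)OC)C1=C(OCc2ccccc2)C(OCc2ccccc2)=C(OC)C#C1.[Li+].[Li+] | intermediate
17 | ring-closed C8-lithiated chroman with C4 still as the lithium aminal alkoxide | COc1ccc(cc1OCc1ccccc1)[C@H]1Oc2[c-]c(OC)c(OCc3ccccc3)c(OCc3ccccc3)c2C([O-])(N(C)OC)[C@@]1(OC)C(=O)OCc1ccccc1.[Li+].[Li+] | intermediate
18 | benzyl (2R,3R)-5,6-bis(benzyloxy)-2-[3-(benzyloxy)-4-methoxyphenyl]-3,7-dimethoxy-4-oxochromane-3-carboxylate | COc1ccc(cc1OCc1ccccc1)[C@H]1Oc2cc(OC)c(OCc3ccccc3)c(OCc3ccccc3)c2C(=O)[C@@]1(OC)C(=O)OCc1ccccc1 | intermediate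
19 | (2R,3R)-5,6-dihydroxy-2-(3-hydroxy-4-methoxyphenyl)-3,7-dimethoxy-4-oxochromane-3-carboxylic acid | COc1ccc(cc1O)[C@H]1Oc2cc(OC)c(O)c(O)c2C(=O)[C@@]1(OC)C(=O)O | intermediate
20 | (2R)-2-(3-hydroxy-4-methoxyphenyl)-3,7-dimethoxy-2H-chromene-4,5,6-triol (enol) | COc1ccc(cc1O)[C@H]1Oc2cc(OC)c(O)c(O)c2C(O)=C1OC | intermediate
21 | (2R,3R)-5,6-dihydroxy-2-(3-hydroxy-4-methoxyphenyl)-3,7-dimethoxychroman-4-one (CNP0393633.1) | COc1ccc([C@H]2Oc3cc(OC)c(O)c(O)c3C(=O)[C@@H]2OC)cc1O | target

**Totals and risks**

Total step count: 9. Longest linear sequence: 6 steps (steps 1, 2, 3, 4, 8, 9).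

Steps most likely to fail:

Step 8. The C-acylation of the fully substituted enolate carbon by the ortho-substituted Weinreb amide may be too slow, or the aminal may collapse before ring closure and expose a β-keto ester alkoxide to retro-aldol cleavage. The fallback sets out from aldehyde 3 and hydroxy ester 13 and returns at 18. Dianion 14 is added to 3 at −78 °C, an aldol addition in place of the acylation that leaves C4 at the carbinol level, where nothing can collapse. More lithium 2,2,6,6-tetramethylpiperidide then generates the same C8–C8a aryne, the alkoxide on C2 closes ring C, and acetic acid quench should give benzyl (2R)-5,6-bis(benzyloxy)-2-[3-(benzyloxy)-4-methoxyphenyl]-4-hydroxy-3,7-dimethoxychromane-3-carboxylate F1 as a mixture at C3 and C4. Dess–Martin periodinane (CH2Cl2, rt) then oxidises the C4 carbinol to 18.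

Step 9. Hydrogenolysis of the benzylic C2–O1 bond or reduction of the C4 ketone may compete with debenzylation. The fallback sets out from 18 and returns at 21. BCl3 with pentamethylbenzene as cation scavenger (CH2Cl2, −78 °C) cleaves the three benzyl ethers and the benzyl ester without hydrogen. After MeOH quench and gentle warming, keto acid 19 decarboxylates through enol 20 to 21. This fallback makes no new compound (F0).

Step 7. Enantio-induction may be insufficient, or the electron-rich α-alkoxy aryl ketone may be reduced too slowly. The fallback sets out from methoxyacetyl chloride 7 and returns at 13. (S)-4-Benzyl-1,3-oxazolidin-2-one is lithiated with n-butyllithium (THF, −78 °C) and acylated with 7 to give (4S)-4-benzyl-3-(methoxyacetyl)-1,3-oxazolidin-2-one F2. Its dibutylboron enolate (Bu2BOTf, i-Pr2NEt, CH2Cl2, −78 °C) undergoes an Evans syn glycolate aldol addition to commercial 3-(benzyloxy)-4-methoxybenzaldehyde to give (4S)-4-benzyl-3-{(2S,3R)-3-[3-(benzyloxy)-4-methoxyphenyl]-3-hydroxy-2-methoxypropanoyl}-1,3-oxazolidin-2-one F3. Lithium benzyloxide (BnOLi, THF, −20 °C) then transesterifies F3 to 13.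

Further compounds

F1 | step 8 | benzyl (2R)-5,6-bis(benzyloxy)-2-[3-(benzyloxy)-4-methoxyphenyl]-4-hydroxy-3,7-dimethoxychromane-3-carboxylate (mixture at C3 and C4) | COc1ccc(cc1OCc1ccccc1)[C@H]1Oc2cc(OC)c(OCc3ccccc3)c(OCc3ccccc3)c2C(O)C1(OC)C(=O)OCc1ccccc1
F0 | step 9 | none | none
F2 | step 7 | (4S)-4-benzyl-3-(methoxyacetyl)-1,3-oxazolidin-2-one | COCC(=O)N1[C@@H](Cc2ccccc2)COC1=O
F3 | step 7 | (4S)-4-benzyl-3-{(2S,3R)-3-[3-(benzyloxy)-4-methoxyphenyl]-3-hydroxy-2-methoxypropanoyl}-1,3-oxazolidin-2-one | COc1ccc(cc1OCc1ccccc1)[C@@H](O)[C@H](OC)C(=O)N1[C@@H](Cc2ccccc2)COC1=O
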